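Readings and results were generated by integration on assumed constants, noise included.

If incoming ligand decomposes while it exchanges, I want to know what each portion of it buys, so I look for a number that stays put from flask to flask.

| setting | blue | red | violet | Wednesday's | Friday's | Tuesday's | Saturday's | Monday's |
|---|---|---|---|---|---|---|---|---|
| starting complex | 0.20 M | 0.20 M | 0.20 M | 0.20 M (fed, over 1.5 min) | 0.20 M | 0.20 M | 0.20 M | 0.20 M (fed, over 15 min) |
| incoming ligand | 0.22 M | 0.31 M | 0.48 M | 0.220 M | 0.220 M (in portions, 2, over 15 min) | 0.220 M (fed, over 15 min) | 0.220 M | 0.220 M |
| remark | run made earlier | run made earlier | run made earlier | all else is in the flask from the start; the feed brings no volume worth counting | first portion at the start, last at 15 min | all else is in the flask from the start; the feed brings no volume worth counting | everything together at the start | all else is in the flask from the start; the feed brings no volume worth counting |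
| time |  |  |  | 20 min | 20 min | 20 min | 20 min | 20 min |

| run | time / min | complex with one exchanged / % | starting complex / % |
|---|---|---|---|
| blue | 1.00 | 31 | 61 |
| blue | 2.00 | 42 | 54 |
| blue | 3.00 | 43 | 52 |
| blue | 6.00 | 47 | 48 |
| blue | 12.0 | 50 | 48 |
| red | 1.33 | 42 | 47 |
| red | 4.00 | 56 | 38 |
| red | 8.00 | 57 | 34 |
| red | 12.0 | 59 | 33 |
| red | 15.0 | 60 | 38 |
| violet | 3.00 | 63 | 23 |
| violet | 6.00 | 65 | 22 |
| violet | 10.0 | 71 | 21 |
| violet | 12.0 | 66 | 17 |
| violet | 15.0 | 67 | 20 |

(each reading ± 1.5 percentage points)

- what was read earlier has a scatter of 1.5 percentage points, one standard deviation
- steps thought possible: complex with two exchanged + incoming ligand <-> leaving ligand + complex with three exchanged; incoming ligand -> decomposed reagent; complex with one exchanged + incoming ligand <-> leaving ligand + complex with two exchanged; starting complex + incoming ligand <-> leaving ligand + complex with one exchanged; leaving ligand -> by-product carried off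

* which flask leads in amount of complex with one exchanged, in percent of the starting complex charged ("all alike" within 1.5 percentage points) (Wednesday's / Friday's / Tuesday's / Saturday's / Monday's / all alike)
* how much complex with one exchanged is there at the end, in percent of the starting complex charged: Wednesday's
* how much complex with one exchanged is there at the end, in percent of the starting complex charged: Friday's
* how much complex with one exchanged is there at the end, in percent of the starting complex charged: Tuesday's
* how much complex with one exchanged is there at the end, in percent of the starting complex charged: Saturday's
* how much complex with one exchanged is there at the end, in percent of the starting complex charged: Monday's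

Exchange and decay both go with the first power of ligand, so their ratio contains no ligand. Neglecting the way back, each bit of ligand decayed lowers the logarithm of the starting complex by a fixed amount. I name that amount the selectivity factor: the natural logarithm of charged over remaining starting complex, divided by the ligand decayed, which is the charge less what the complexes hold. The blue plateau reads 6.55 L mol⁻¹.

The first setting is the amount of ligand. By hand, more ligand means more decayed and a deeper logarithm at the same factor. Red reads 6.93 L mol⁻¹ and violet 5.47 L mol⁻¹, so the factor sags but holds. I freeze blue's, since blue has Saturday's charges.

The factor also gives a clock. Blue's first reading means 0.0754 M had decayed, leaving about 0.0506 M free, so a ligand lifetime of about 1.79 min.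

The second setting is when the ligand enters. The rule holds no time, and the last portion still has 5.00 min, longer than that lifetime. So I put Friday's and Tuesday's beside Saturday's, near blue's 50%.

The third setting is when the complex enters. Wednesday's average complex arrives after 34.2% of the ligand has decayed, so I put it clearly lower. Monday's feed is longer than the lifetime, and about 12.0% of its complex arrives within one lifetime, so I expect about that much exchanged.

The forecast gives Saturday's the lead, with Wednesday's 51.8%, Friday's 50%, Tuesday's 50%, Saturday's 52% and Monday's 50%, holding that “The final state therefore mostly forgets the addition order”; on Wednesday's and Monday's my reckoning differs.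

The flasks give Saturday's the lead, with complex with one exchanged at 38.0% for Wednesday's, 46.1% for Friday's, 46.4% for Tuesday's, 48.3% for Saturday's and 10.1% for Monday's.

    complex with two exchanged + incoming ligand ⇌ leaving ligand + complex with three exchanged (K = 0.810, k = 0.0510 L mol⁻¹ s⁻¹)
    incoming ligand → decomposed reagent (k = 0.00790 s⁻¹)
    complex with one exchanged + incoming ligand ⇌ leaving ligand + complex with two exchanged (K = 0.180, k = 0.120 L mol⁻¹ s⁻¹)
    starting complex + incoming ligand ⇌ leaving ligand + complex with one exchanged (K = 5.80, k = 0.0630 L mol⁻¹ s⁻¹)
    leaving ligand → by-product carried off (k = 0.00670 s⁻¹)

Now I take Saturday's flask with 0.050 M of starting complex. That neighbour ends with 0.171 M of decomposed reagent, so the rule with blue's factor leaves 32.6% of its starting complex. The neighbour holds 28.1% of its starting complex and 53.5% as complex with one exchanged.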